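## Analysis of the target

The core is an eight-membered carbocycle. In the numbering used here, C1 carries the acetate, C2 is the ring CH2, C3 carries the methyl group, C4 and C6 are the cyclopropane CH carbons (bridged by the C5 methylene), C7=C8 is a tetrasubstituted double bond and C9 carries the side chain. C7=C8 is also the α,β-bond of a butenolide: C7 bears the lactone carbonyl and C8 the OCH2 group. There are six stereocentres: C1 (R), C3 (R), C4 (S), C6 (S), C9 (S) and C1′ (R) in the side chain. The acetoxy group, the side chain and the cyclopropane methylene lie on one face of the eight-membered ring, and the C3 methyl lies on the other. The side chain ends in an (E)-allylic tertiary hydroperoxide, which tolerates neither reductants, low-valent metals, phosphines nor base and therefore has to be made last. The butenolide is base-sensitive (acidic C–H at the OCH2 group and at C9), and the cyclopropane is conjugated with it. The difficulties are the closure of an eight-membered ring that contains a tetrasubstituted alkene, the placing of C1 and C3 relative to C9 and the cyclopropane, and the handling of three different C=C bonds. The strategy rests on the segment C1–C2–C3: C1 is a carbinol carbon, C2 a CH2 and C3 a methyl-bearing CH, so C3 can be carried as C=CH2. The C1–C2 bond is then the bond of a homoallylic alcohol, the bond an allyl metal makes when it adds to an aldehyde.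

## Retrosynthetic reasoning

**Hydroperoxide.** The O–C5′ bond of 35 is cut last. The acetate 34 with a 2-methylalk-2-ene terminus is the substrate of a Schenck ene reaction, which moves the double bond to C3′=C4′ and puts OOH on the tertiary carbon. Nothing after this step has to tolerate the peroxide.

**Acetate and C3 methyl.** 34 comes from alcohol 33 by acylation. The C3–H bond of 33 is cut back to the exocyclic methylene of 32. The free C1 hydroxyl of 32 is homoallylic to that alkene and can deliver hydrogen to its own face, which gives the methyl trans to oxygen. This is why acetylation follows the hydrogenation.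

**Ring closure (key disconnection).** In 32 the C1–C2 bond is cut. It is the only ring bond that lies between a carbinol carbon and an allylic CH2, so the cut gives an aldehyde at C1 and an allylic bromide in one molecule, 30. The other candidates, C6–C7 and C8–C9, are sp2–sp3 bonds that are easier to make between two separate fragments. The forward reaction is an intramolecular Nozaki–Hiyama–Kishi allylation. It has to close the eight-membered ring, set C1 under the influence of C9 and leave the enolisable C9 centre and the lactone alone. The 2-substituted allyl unit is symmetric, so regiochemistry is not an issue.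

**Preparing the cyclisation substrate.** 30 is taken back to bromo alcohol 29, diol 28 and the doubly protected 27. The aldehyde is unveiled only in the last step before cyclisation, because C9–H is α to the aldehyde and γ to the lactone carbonyl. The bromide is made after the fragment coupling, because an allylic bromide would not survive a palladium-catalysed step.

**Fragment union.** In 27 the C6–C7 bond is cut, which gives chlorobutenolide 13 and cyclopropylstannane 24. The cut divides the molecule into two halves of similar size, each with its own stereocentres. The forward reaction is a Negishi coupling of the cyclopropylzinc reagent 26, which retains configuration at C6 and needs no base. A boron-based coupling of a cyclopropyl ester would need strong aqueous base and heat, which the butenolide and C9 would not tolerate.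

**Butenolide half.** The C7=C8 bond of 13 is cut to chloromethyl ketone 9 and phosphonate salt 11 (ester 12, intramolecular Horner–Wadsworth–Emmons reaction). The chlorine on C7 is brought in with the phosphonate. Electrophilic halogenation of a finished butenolide is not possible here, because the trisubstituted alkene of the side chain would react first. 9 goes back through Weinreb amide 8 and 7 to imide 6. The C9–C1 bond of 6 is cut to imide 4, made from acid 1 and auxiliary 2. The carboxyl carbon of 1 becomes C8, its α-carbon C9 and the added hydroxymethyl carbon C1. The auxiliary decides C9, and the C1′ centre comes from 1 unchanged.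

**Cyclopropane half.** The exocyclic methylene of 24 is cut to ketone 23, and the C–C bond next to the carbonyl to aldehyde 18 and the alkoxymethyl reagent 21 (from 20, made from 19). 18 comes from cyclopropylmethanol 17, whose ring is made by asymmetric cyclopropanation of the (Z)-allylic alcohol 16, available from 14. Tin is chosen as the metal on C6 because it survives the organolithium addition and the Wittig step. A boronic ester would not survive the organolithium addition.

## Alternatives that were turned down

**Alternative 1:** Semipinacol ring expansion. The bond between the two cyclopropane CH carbons (C4–C6) is disconnected. The precursor is the cis-bicyclo[5.2.0]nonane A1, which has a ring-fusion tertiary alcohol and a neighbouring cyclobutyl mesylate. In the forward step the ring-fusion bond migrates to the mesylate carbon, which contracts the four-membered ring to the cyclopropane and enlarges the seven-membered ring to the cyclopropyl ketone A2.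
- For it: the shift is stereospecific, it makes the cis-cyclopropane and the eight-membered ring in one operation, and it avoids a medium-ring closure from an open chain. On the entropy of ring formation it is stronger than the chosen route.
- Against it: A1 carries six stereocentres and needs the migrating bond exactly anti to the leaving group, so it is about as hard to make as the target. The cationic character next to a strained ring invites cyclobutyl–cyclopropylcarbinyl scrambling. After the shift the butenolide still has to be built on a cyclopropyl ketone, which costs several steps at a hindered carbonyl.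
- Comparison: the chosen strategy offers two fragments of about seven steps each and only three steps after ring closure.

**Alternative 2:** Transannular Horner–Wadsworth–Emmons reaction. The C7=C8 bond is disconnected. In the eleven-membered keto-phosphonate lactone A3 the carbanion at C7 adds to the C8 ketone and eliminates phosphate, which closes the butenolide and the cyclooctene together to give A4.
- For it: the olefination places the double bond without ambiguity, and an eleven-membered lactonisation is easier than an eight-membered carbocyclisation. No halogen at C7 and no cross-coupling are needed. On these points it is as strong as or stronger than the chosen route.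
- Against it: all stereocentres, including C1 and C3, have to be set on an open chain without help from the ring. The C8 ketone is flanked by the C9 stereocentre and would meet the olefination base. The transannular step has to form a tetrasubstituted alkene while folding a large ring around a cyclopropane.
- Comparison: the chosen strategy sets C1 and C3 late, using the ring and the C1 hydroxyl as control elements, and is more convergent.

**Alternative 3:** Claisen ring expansion. The C2–C3 bond is disconnected. The butenolide-fused 2-methylene-6-propenyl-dihydropyran A5 rearranges on heating: the O–C bond at the doubly allylic carbon breaks as the exocyclic methylene bonds to the propenyl terminus, which gives the cyclooctadienone A6.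
- For it: the sigmatropic shift needs no high dilution and transfers chirality from the C–O stereocentre to C3. In control of C3 it is stronger than a directed hydrogenation.
- Against it: A5 needs an exocyclic enol ether next to a doubly allylic ether that ionises easily. In A6 the C9 centre is α to a ketone and γ to the lactone carbonyl. The cyclopropane still has to be added to a Z-alkene that is conjugated with the butenolide, with no reagent control over its face, and the ketone has to be reduced selectively.
- Comparison: the chosen strategy fixes the cyclopropane configuration by reagent control before the ring exists and leaves only hydrogenation, acetylation and oxygenation after the ring closure.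

Key step: step 19

## Route

Remark: compounds 20–27 carry a 1-ethoxyethyl acetal and are mixtures of epimers at the acetal carbon (22 also at the carbinol carbon). These centres are removed in steps 13 and 16 and are left undefined in the SMILES.

Remark: the facial sense of step 9 is assigned from the face rule of the dioxaborolane-controlled cyclopropanation, under which the (4S,5S) ligand should give the (1S,2S) product. If the sense should be opposite, the enantiomeric ligand is used.

Step 1
Reactants: 1 (R)-citronellic acid [(3R)-3,7-dimethyloct-6-enoic acid]; 2 (S)-4-benzyl-1,3-oxazolidin-2-one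
Product: 4 (S)-4-benzyl-3-[(3R)-3,7-dimethyloct-6-enoyl]-1,3-oxazolidin-2-one, via mixed pivalic anhydride 3 (not isolated)
Conditions: PivCl, Et3N, THF, −20 °C; then LiCl, 2, −20 °C → rt
Reagents that add atoms: none
Why: N-acylation of the oxazolidinone by a mixed anhydride (LiCl/Et3N variant); no stereocentre is touched and the C1′ centre comes unchanged from 1.

Step 2
Reactants: 4
Product: 6 (S)-4-benzyl-3-[(2R,3R)-2-(hydroxymethyl)-3,7-dimethyloct-6-enoyl]-1,3-oxazolidin-2-one, via Z-chlorotitanium enolate 5 (not isolated)
Conditions: TiCl4, i-Pr2NEt, CH2Cl2, 0 °C; then 1,3,5-trioxane, TiCl4, 0 °C, quenched as soon as 5 is consumed; aq NH4Cl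
Reagents that add atoms: 1,3,5-trioxane, C1OCOCO1
Why: Evans titanium-enolate hydroxymethylation (formaldehyde aldol); the chelated Z-enolate is attacked on the face away from the benzyl group, which sets the future C9 centre, and the new CH2OH carbon is the future C1.

Step 3
Reactants: 6
Product: 7 (2R,3R)-2-(hydroxymethyl)-N-methoxy-N,3,7-trimethyloct-6-enamide
Conditions: MeONHMe·HCl, AlMe3, CH2Cl2, −15 → 0 °C
Reagents that add atoms: N,O-dimethylhydroxylamine hydrochloride, CNOC.Cl
Why: Aluminium-amide transamidation to the Weinreb amide; the free β-hydroxyl binds aluminium and steers attack to the exocyclic carbonyl, the medium is non-basic so C9 should keep its configuration, and the auxiliary is recovered.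

Step 4
Reactants: 7
Product: 8 (2R,3R)-2-[(tert-butyldimethylsilyloxy)methyl]-N-methoxy-N,3,7-trimethyloct-6-enamide
Conditions: TBSCl, imidazole, CH2Cl2, rt
Reagents that add atoms: tert-butyldimethylsilyl chloride, CC(C)(C)[Si](C)(C)Cl
Why: Silylation of the primary alcohol; the ether keeps the C1 oxygen from cyclising onto the α-chloro ketone of the next step.

Step 5
Reactants: 8
Product: 9 (3R,4R)-3-[(tert-butyldimethylsilyloxy)methyl]-1-chloro-4,8-dimethylnon-7-en-2-one
Conditions: ICH2Cl, MeLi·LiBr, THF, −78 °C; aq NH4Cl at −78 °C
Reagents that add atoms: chloroiodomethane, ClCI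
Why: Carbenoid homologation of a Weinreb amide; the chelated tetrahedral adduct is stable at −78 °C, so one chloromethyl group adds and the α-chloro ketone appears only on work-up, with no base present to epimerise C9.

Step 6
Reactants: 10 triethyl 2-chloro-2-phosphonoacetate
Product: 11 potassium 2-chloro-2-(diethoxyphosphoryl)acetate
Conditions: KOH (1.0 equiv), EtOH–H2O, 0 °C → rt; evaporated and dried
Reagents that add atoms: potassium hydroxide, [K+].[OH-]
Why: Saponification; the carboxylic ester is far more electrophilic than the phosphonate esters and is cleaved selectively.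

Step 7
Reactants: 9; 11
Product: 13 3-chloro-4-[(2S,3R)-1-(tert-butyldimethylsilyloxy)-3,7-dimethyloct-6-en-2-yl]furan-2(5H)-one, via keto ester 12 (not isolated)
Conditions: NaI (cat.), DMF, rt; then LiCl, i-Pr2NEt, 0 °C → rt
Reagents that add atoms: none
Why: SN2 displacement of the α-keto chloride by the carboxylate, then intramolecular Horner–Wadsworth–Emmons olefination under Masamune–Roush conditions; the five-membered closure forms C7=C8 with chlorine already on C7, and the mild amine base should leave C9 alone.

Step 8
Reactants: 14 propargyl alcohol
Product: 16 (Z)-3-(tributylstannyl)prop-2-en-1-ol, via cyclic lithium vinylalanate 15 (not isolated)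
Conditions: LiAlH4, THF, 0 °C → rt; then Bu3SnOTf, −78 °C → rt
Reagents that add atoms: tributyltin trifluoromethanesulfonate, CCCC[Sn](CCCC)(CCCC)OS(=O)(=O)C(F)(F)F
Why: Hydroxyl-directed trans-hydroalumination puts aluminium on the terminal carbon cis to the CH2O group; tin replaces aluminium with retention, which gives the Z-alkene.

Step 9
Reactants: 16
Product: 17 [(1S,2S)-2-(tributylstannyl)cyclopropyl]methanol
Conditions: Zn(CH2I)2·DME (from Et2Zn, CH2I2, DME), (4S,5S)-2-butyl-N,N,N′,N′-tetramethyl-1,3,2-dioxaborolane-4,5-dicarboxamide (1.2 equiv), CH2Cl2, −10 °C → rt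
Reagents that add atoms: diiodomethane, ICI
Why: Charette asymmetric Simmons–Smith cyclopropanation; the zinc alkoxide bound to the chiral dioxaborolane delivers CH2 to one alkene face, and syn addition turns the Z-alkene into the cis-cyclopropane, which sets the future C4 and C6.

Step 10
Reactants: 17
Product: 18 (1S,2S)-2-(tributylstannyl)cyclopropane-1-carbaldehyde
Conditions: Dess–Martin periodinane, NaHCO3, CH2Cl2, 0 °C
Reagents that add atoms: none
Why: Dess–Martin oxidation under buffered conditions; no amine base is present, so the cis-aldehyde should not epimerise to trans.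

Step 11
Reactants: 19 (tributylstannyl)methanol
Product: 20 tributyl[(1-ethoxyethoxy)methyl]stannane
Conditions: ethyl vinyl ether, PPTS (cat.), CH2Cl2, rt
Reagents that add atoms: ethyl vinyl ether, C=COCC
Why: Acid-catalysed acetal formation; the acetal tolerates organolithium reagents and is removed later by mild acid.

Step 12
Reactants: 18; 20
Product: 22 2-(1-ethoxyethoxy)-1-[(1S,2S)-2-(tributylstannyl)cyclopropyl]ethan-1-ol, via alkoxymethyllithium 21 (not isolated)
Conditions: 20, n-BuLi, THF, −78 °C; then 18, −78 °C; aq NH4Cl
Reagents that add atoms: none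
Why: Tin–lithium exchange on the α-alkoxymethylstannane is fast at −78 °C, where the cyclopropyl–tin bond of 18 is inert, and the resulting carbanion adds to the aldehyde; the carbinol configuration does not matter.

Step 13
Reactants: 22
Product: 23 2-(1-ethoxyethoxy)-1-[(1S,2S)-2-(tributylstannyl)cyclopropyl]ethan-1-one
Conditions: Dess–Martin periodinane, NaHCO3, CH2Cl2, 0 °C → rt
Reagents that add atoms: none
Why: Dess–Martin oxidation of the secondary alcohol; the bicarbonate buffer protects the acetal.

Step 14
Reactants: 23
Product: 24 tributyl{(1S,2S)-2-[3-(1-ethoxyethoxy)prop-1-en-2-yl]cyclopropyl}stannane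
Conditions: Ph3PCH3Br, KOt-Bu, THF, 0 °C → rt
Reagents that add atoms: methyltriphenylphosphonium bromide, C[P+](c1ccccc1)(c1ccccc1)c1ccccc1.[Br-]
Why: Wittig methylenation of an electrophilic α-alkoxy ketone; a cyclopropyl α-hydrogen is hard to remove, so the cis arrangement should hold.

Step 15
Reactants: 24; 13
Product: 27 4-[(2S,3R)-1-(tert-butyldimethylsilyloxy)-3,7-dimethyloct-6-en-2-yl]-3-{(1S,2R)-2-[3-(1-ethoxyethoxy)prop-1-en-2-yl]cyclopropyl}furan-2(5H)-one, via cyclopropyllithium 25 (not isolated), via cyclopropylzinc chloride 26 (not isolated)
Conditions: 24, n-BuLi, THF, −78 → 0 °C; ZnCl2, −78 °C → rt; then 13, Pd2(dba)3 (2.5 mol%), XPhos (10 mol%), THF, 50 °C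
Reagents that add atoms: none
Why: Tin–lithium exchange gives a configurationally stable cyclopropyllithium; transmetalation to zinc and Negishi coupling with the activated α-chloro enoate go with retention at C6, so the cis ring fusion is carried into 27, and the base-free medium spares the butenolide and C9.

Step 16
Reactants: 27
Product: 28 3-[(1S,2R)-2-(3-hydroxyprop-1-en-2-yl)cyclopropyl]-4-[(2S,3R)-1-hydroxy-3,7-dimethyloct-6-en-2-yl]furan-2(5H)-one
Conditions: CSA (0.2 equiv), MeOH, 0 °C → rt
Reagents that add atoms: none
Why: Acid-catalysed methanolysis removes the acetal and the primary silyl ether in one operation; the acid is too weak to touch the trisubstituted alkene or the vinylcyclopropane.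

Step 17
Reactants: 28
Product: 29 3-[(1S,2R)-2-(3-bromoprop-1-en-2-yl)cyclopropyl]-4-[(2S,3R)-1-hydroxy-3,7-dimethyloct-6-en-2-yl]furan-2(5H)-one
Conditions: NBS, Me2S, CH2Cl2, −20 → 0 °C
Reagents that add atoms: N-bromosuccinimide, O=C1CCC(=O)N1Br
Why: Corey–Kim halogenation; only the allylic alkoxysulfonium salt is displaced by bromide at 0 °C, while the hindered saturated C1 alcohol is returned on aqueous work-up, and no free electrophilic bromine is present to attack the side-chain alkene.

Step 18
Reactants: 29
Product: 30 (2S,3R)-2-{4-[(1S,2R)-2-(3-bromoprop-1-en-2-yl)cyclopropyl]-5-oxo-2,5-dihydrofuran-3-yl}-3,7-dimethyloct-6-enal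
Conditions: Dess–Martin periodinane, NaHCO3, CH2Cl2, 0 °C; used at once
Reagents that add atoms: none
Why: Buffered Dess–Martin oxidation gives the aldehyde without base; 30 is not stored because C9–H is α to the aldehyde and γ to the lactone carbonyl.

Step 19
Reactants: 30
Product: 32 tricyclic homoallylic alcohol (1R,4R,6S,9S)-1-hydroxy-3-methylidene-9-[(2R)-6-methylhept-5-en-2-yl] compound with the cis-C4/C6 cyclopropane and the C7=C8 butenolide (numbering of the analysis), via allylchromium(III) species 31 (not isolated)
Conditions: CrCl2 (8 equiv), THF, 4 Å MS, rt; 30 added over 10 h to a final concentration of about 2 mM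
Reagents that add atoms: none
Why: Two single-electron transfers from chromium(II) turn the allylic C–Br bond of 30 into the allylchromium(III) species 31, which adds to the aldehyde through a closed six-membered chair-like transition state with allylic transposition. The closest known reaction type is the intramolecular Nozaki–Hiyama–Kishi (Barbier-type) allylation of an aldehyde to a medium ring. The ring that closes is the eight-membered carbocycle, in the 8-exo-trig mode; because the 2-substituted allyl unit is symmetric, attack through either terminus gives the same C1–C2 bond and the same exocyclic methylene at C3. The new stereocentre C1 is controlled by C9: the ring tether holds C8 gauche to the forming bond, the branched side chain takes the position anti to it, and the carbonyl oxygen ends on the side-chain face (Felkin-type arrangement), which is the required 1R configuration with OH cis to the side chain. The step needs ring closure to win over intermolecular coupling; this is secured by high dilution and by the cis-cyclopropane and the C7=C8 bond, which hold C4, C6, C7 and C8 rigid and turn the chain ends toward each other. It also needs selectivity for the aldehyde over the lactone, which is inherent to allylchromium reagents, and no epimerisation at C9, which the neutral non-basic medium and the immediate use of 30 secure. The intermediate allyl radical carries its spin on the two terminal carbons and not on the carbon bound to the cyclopropane, so opening of the three-membered ring is not expected.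

Step 20
Reactants: 32
Product: 33 tricyclic alcohol (1R,3R,4S,6S,9S)-1-hydroxy-3-methyl-9-[(2R)-6-methylhept-5-en-2-yl] compound with the cis-C4/C6 cyclopropane and the C7=C8 butenolide
Conditions: H2 (about 60 atm), [Rh(nbd)(dppb)]BF4 (10 mol%), CH2Cl2, rt
Reagents that add atoms: none
Why: Hydroxyl-directed hydrogenation; the cationic rhodium centre binds the homoallylic C1–OH and delivers hydrogen to the alkene face syn to oxygen, which places the C3 methyl trans to the oxygen, while the unbound trisubstituted and tetrasubstituted alkenes should react far more slowly and high pressure suppresses alkene migration.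

Step 21
Reactants: 33
Product: 34 tricyclic acetate (1R,3R,4S,6S,9S)-1-acetoxy-3-methyl-9-[(2R)-6-methylhept-5-en-2-yl] compound with the cis-C4/C6 cyclopropane and the C7=C8 butenolide
Conditions: Ac2O, DMAP, Et3N, CH2Cl2, 0 °C → rt
Reagents that add atoms: acetic anhydride, CC(=O)OC(C)=O
Why: DMAP-catalysed acylation of the secondary alcohol; no stereocentre is affected.

Step 22
Reactants: 34
Product: 35 CNP0205234.1, the (1R,3R,4S,6S,9S)-1-acetoxy-3-methyl tricyclic butenolide carrying the (2R,4E)-6-hydroperoxy-6-methylhept-4-en-2-yl side chain at C9
Conditions: O2, tetraphenylporphyrin (cat.), visible light, CH2Cl2, 0 °C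
Reagents that add atoms: oxygen, O=O
Why: Schenck ene reaction of singlet oxygen with the only electron-rich alkene; abstraction of a C3′ hydrogen with C–O bond formation at the tertiary carbon gives the (E)-allylic tertiary hydroperoxide, and the regioisomeric secondary hydroperoxide from methyl-hydrogen abstraction is expected alongside and has to be separated.

## Compound list

1 | (R)-citronellic acid, (3R)-3,7-dimethyloct-6-enoic acid | OC(=O)C[C@H](C)CCC=C(C)C | starting material
2 | (S)-4-benzyl-1,3-oxazolidin-2-one | O=C1OC[C@H](Cc2ccccc2)N1 | starting material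
3 | mixed pivalic (3R)-3,7-dimethyloct-6-enoic anhydride | CC(C)(C)C(=O)OC(=O)C[C@H](C)CCC=C(C)C | intermediate (not isolated)
4 | (S)-4-benzyl-3-[(3R)-3,7-dimethyloct-6-enoyl]-1,3-oxazolidin-2-one | O=C1OC[C@H](Cc2ccccc2)N1C(=O)C[C@H](C)CCC=C(C)C | intermediate
5 | Z-chlorotitanium enolate of 4 | O=C1OC[C@H](Cc2ccccc2)N1/C(O[Ti](Cl)(Cl)Cl)=C/[C@H](C)CCC=C(C)C | intermediate (not isolated)
6 | (S)-4-benzyl-3-[(2R,3R)-2-(hydroxymethyl)-3,7-dimethyloct-6-enoyl]-1,3-oxazolidin-2-one | O=C1OC[C@H](Cc2ccccc2)N1C(=O)[C@@H](CO)[C@H](C)CCC=C(C)C | intermediate
7 | (2R,3R)-2-(hydroxymethyl)-N-methoxy-N,3,7-trimethyloct-6-enamide | CON(C)C(=O)[C@@H](CO)[C@H](C)CCC=C(C)C | intermediate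
8 | (2R,3R)-2-[(tert-butyldimethylsilyloxy)methyl]-N-methoxy-N,3,7-trimethyloct-6-enamide | CON(C)C(=O)[C@@H](CO[Si](C)(C)C(C)(C)C)[C@H](C)CCC=C(C)C | intermediate
9 | (3R,4R)-3-[(tert-butyldimethylsilyloxy)methyl]-1-chloro-4,8-dimethylnon-7-en-2-one | ClCC(=O)[C@@H](CO[Si](C)(C)C(C)(C)C)[C@H](C)CCC=C(C)C | intermediate
10 | triethyl 2-chloro-2-phosphonoacetate | CCOC(=O)C(Cl)P(=O)(OCC)OCC | starting material
11 | potassium 2-chloro-2-(diethoxyphosphoryl)acetate | [K+].[O-]C(=O)C(Cl)P(=O)(OCC)OCC | intermediate
12 | (3R,4R)-3-[(tert-butyldimethylsilyloxy)methyl]-4,8-dimethyl-2-oxonon-7-en-1-yl 2-chloro-2-(diethoxyphosphoryl)acetate | CCOP(=O)(OCC)C(Cl)C(=O)OCC(=O)[C@@H](CO[Si](C)(C)C(C)(C)C)[C@H](C)CCC=C(C)C | intermediate (not isolated)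
13 | 3-chloro-4-[(2S,3R)-1-(tert-butyldimethylsilyloxy)-3,7-dimethyloct-6-en-2-yl]furan-2(5H)-one | ClC1=C(COC1=O)[C@@H](CO[Si](C)(C)C(C)(C)C)[C@H](C)CCC=C(C)C | intermediate
14 | propargyl alcohol | C#CCO | starting material
15 | lithium 2,2-dihydrido-2,5-dihydro-1,2-oxaalumol-2-uide (cyclic Z-vinylalanate) | [Li+].[AlH2-]1OCC=C1 | intermediate (not isolated)
16 | (Z)-3-(tributylstannyl)prop-2-en-1-ol | CCCC[Sn](CCCC)(CCCC)/C=C\CO | intermediate
17 | [(1S,2S)-2-(tributylstannyl)cyclopropyl]methanol | OC[C@@H]1C[C@@H]1[Sn](CCCC)(CCCC)CCCC | intermediate
18 | (1S,2S)-2-(tributylstannyl)cyclopropane-1-carbaldehyde | O=C[C@@H]1C[C@@H]1[Sn](CCCC)(CCCC)CCCC | intermediate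
19 | (tributylstannyl)methanol | OC[Sn](CCCC)(CCCC)CCCC | starting material
20 | tributyl[(1-ethoxyethoxy)methyl]stannane | CCOC(C)OC[Sn](CCCC)(CCCC)CCCC | intermediate
21 | [(1-ethoxyethoxy)methyl]lithium | [Li]COC(C)OCC | intermediate (not isolated)
22 | 2-(1-ethoxyethoxy)-1-[(1S,2S)-2-(tributylstannyl)cyclopropyl]ethan-1-ol | CCOC(C)OCC(O)[C@@H]1C[C@@H]1[Sn](CCCC)(CCCC)CCCC | intermediate
23 | 2-(1-ethoxyethoxy)-1-[(1S,2S)-2-(tributylstannyl)cyclopropyl]ethan-1-one | CCOC(C)OCC(=O)[C@@H]1C[C@@H]1[Sn](CCCC)(CCCC)CCCC | intermediate
24 | tributyl{(1S,2S)-2-[3-(1-ethoxyethoxy)prop-1-en-2-yl]cyclopropyl}stannane | CCOC(C)OCC(=C)[C@@H]1C[C@@H]1[Sn](CCCC)(CCCC)CCCC | intermediate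
25 | {(1S,2S)-2-[3-(1-ethoxyethoxy)prop-1-en-2-yl]cyclopropyl}lithium | CCOC(C)OCC(=C)[C@@H]1C[C@@H]1[Li] | intermediate (not isolated)
26 | {(1S,2S)-2-[3-(1-ethoxyethoxy)prop-1-en-2-yl]cyclopropyl}zinc chloride | CCOC(C)OCC(=C)[C@@H]1C[C@@H]1[Zn]Cl | intermediate (not isolated)
27 | 4-[(2S,3R)-1-(tert-butyldimethylsilyloxy)-3,7-dimethyloct-6-en-2-yl]-3-{(1S,2R)-2-[3-(1-ethoxyethoxy)prop-1-en-2-yl]cyclopropyl}furan-2(5H)-one | CCOC(C)OCC(=C)[C@@H]1C[C@@H]1C1=C(COC1=O)[C@@H](CO[Si](C)(C)C(C)(C)C)[C@H](C)CCC=C(C)C | intermediate
28 | 3-[(1S,2R)-2-(3-hydroxyprop-1-en-2-yl)cyclopropyl]-4-[(2S,3R)-1-hydroxy-3,7-dimethyloct-6-en-2-yl]furan-2(5H)-one | OCC(=C)[C@@H]1C[C@@H]1C1=C(COC1=O)[C@@H](CO)[C@H](C)CCC=C(C)C | intermediate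
29 | 3-[(1S,2R)-2-(3-bromoprop-1-en-2-yl)cyclopropyl]-4-[(2S,3R)-1-hydroxy-3,7-dimethyloct-6-en-2-yl]furan-2(5H)-one | BrCC(=C)[C@@H]1C[C@@H]1C1=C(COC1=O)[C@@H](CO)[C@H](C)CCC=C(C)C | intermediate
30 | (2S,3R)-2-{4-[(1S,2R)-2-(3-bromoprop-1-en-2-yl)cyclopropyl]-5-oxo-2,5-dihydrofuran-3-yl}-3,7-dimethyloct-6-enal | BrCC(=C)[C@@H]1C[C@@H]1C1=C(COC1=O)[C@@H](C=O)[C@H](C)CCC=C(C)C | intermediate
31 | allylchromium(III) dichloride derived from 30 | Cl[Cr](Cl)CC(=C)[C@@H]1C[C@@H]1C1=C(COC1=O)[C@@H](C=O)[C@H](C)CCC=C(C)C | intermediate (not isolated)
32 | tricyclic homoallylic alcohol, (1R,4R,6S,9S)-1-hydroxy-3-methylidene, C9 side chain (2R)-6-methylhept-5-en-2-yl | O[C@@H]1CC(=C)[C@@H]2C[C@@H]2C2=C(COC2=O)[C@@H]1[C@H](C)CCC=C(C)C | intermediate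
33 | tricyclic alcohol, (1R,3R,4S,6S,9S)-1-hydroxy-3-methyl, C9 side chain (2R)-6-methylhept-5-en-2-yl | O[C@@H]1C[C@@H](C)[C@@H]2C[C@@H]2C2=C(COC2=O)[C@@H]1[C@H](C)CCC=C(C)C | intermediate
34 | tricyclic acetate, (1R,3R,4S,6S,9S)-1-acetoxy-3-methyl, C9 side chain (2R)-6-methylhept-5-en-2-yl | CC(=O)O[C@@H]1C[C@@H](C)[C@@H]2C[C@@H]2C2=C(COC2=O)[C@@H]1[C@H](C)CCC=C(C)C | intermediate
35 | CNP0205234.1, tricyclic acetate with the (2R,4E)-6-hydroperoxy-6-methylhept-4-en-2-yl side chain | CC(=O)O[C@@H]1C[C@@H](C)[C@@H]2C[C@@H]2C2=C(COC2=O)[C@@H]1[C@H](C)C/C=C/C(C)(C)OO | target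

## Step count and least certain steps

Total: 22 steps. Longest linear sequence: 14 steps (1 → 35 through steps 1–5, 7, 15–22; the sequence from 14 through steps 8–10, 12–22 is equally long).

**Step 19 (key step).** Two processes can fail. Ring closure may lose to intermolecular coupling or to simple reduction of the C–Br bond, because an eight-membered ring forms slowly; slower addition and higher dilution answer this. More likely, attack on the wrong aldehyde face gives the C1 epimer, because the transition state of a medium ring is hard to predict. The fallback changes how C1 is set. It sets out from 32 obtained together with, or as, its C1 epimer F1. The mixture is oxidised with Dess–Martin periodinane to the β,γ-unsaturated ketone F2. Reduction with NaBH4/CeCl3 in MeOH–THF at −78 °C should bring hydride in anti to the C9 side chain and return the route to 32.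

**Step 2.** Lewis-acid-activated formaldehyde may attack the trisubstituted alkene (Prins or ene reaction) once the enolate is consumed. The fallback avoids the Lewis acid. It sets out from 4: the sodium enolate (NaHMDS, THF, −78 °C) is alkylated with benzyl chloromethyl ether in the same facial sense to give the benzyl ether F3. BCl3 in CH2Cl2 at −78 °C removes the benzyl group and the route is rejoined at 6.

**Step 7.** The chlorine-stabilised phosphonate carbanion may add too slowly to the hindered ketone. Base-induced enolisation toward C9 could then compete, with epimerisation or β-elimination of the silyloxy group. The fallback replaces the olefination by a reductive aldol. It sets out from 9: potassium dichloroacetate gives the dichloroacetate ester F4. SmI2 (2 equiv, THF, −78 °C) closes the ring by an intramolecular Reformatsky-type addition to the chlorohydrin lactone F5. Dehydration with MsCl/Et3N comes back to 13.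

**Step 15.** Tin–lithium exchange on the hindered cis-substituted stannane needs 0 °C and may be incomplete, or butyllithium may attack the allylic acetal. The fallback makes the same organolithium at low temperature. It sets out from 24: iododestannylation (I2, CH2Cl2, 0 °C, retention) gives the iodide F6. Iodine–lithium exchange with t-BuLi (2 equiv, Et2O, −78 °C) comes back to the route at 25, and transmetalation and coupling follow as before.

**Step 20.** The catalyst may also saturate the side-chain alkene, move the exocyclic double bond into the ring, or open the vinylcyclopropane by hydrogenolysis. The fallback is a metal-free reduction with diimide (2-nitrobenzenesulfonyl hydrazide, Et3N, CH2Cl2, rt). Diimide reduces only the unhindered 1,1-disubstituted alkene, but the face is then set by the ring shape and not by the hydroxyl. It sets out from 32, comes back at 33 and makes no new compound.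

**Step 22.** Abstraction of a methyl hydrogen instead of a C3′ hydrogen gives the secondary hydroperoxide, since both ene modes are open to a trisubstituted alkene; the material balance may be poor. The fallback builds the tertiary C–O bond regiospecifically. It sets out from 34:
- mCPBA gives the side-chain epoxide F7.
- Phenylselenide (from PhSeSePh and NaBH4 in EtOH) opens it at the secondary carbon to the hydroxy selenide F8.
- H2O2 gives the selenoxide F9 (not isolated), which eliminates away from the carbinol to the (E)-allylic tertiary alcohol F10.
- Acid-catalysed perhydrolysis (50% H2O2, cat. H2SO4, Et2O, 0 °C) at the tertiary allylic centre comes back at 35.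

## Further compounds

F1 | step 19 | C1 epimer of 32, (1S,4R,6S,9S)-1-hydroxy-3-methylidene tricyclic alcohol | O[C@H]1CC(=C)[C@@H]2C[C@@H]2C2=C(COC2=O)[C@@H]1[C@H](C)CCC=C(C)C
F2 | step 19 | tricyclic C1 ketone with C3 methylidene | O=C1CC(=C)[C@@H]2C[C@@H]2C2=C(COC2=O)[C@@H]1[C@H](C)CCC=C(C)C
F3 | step 2 | (S)-4-benzyl-3-[(2R,3R)-2-(benzyloxymethyl)-3,7-dimethyloct-6-enoyl]-1,3-oxazolidin-2-one | O=C1OC[C@H](Cc2ccccc2)N1C(=O)[C@@H](COCc3ccccc3)[C@H](C)CCC=C(C)C
F4 | step 7 | (3R,4R)-3-[(tert-butyldimethylsilyloxy)methyl]-4,8-dimethyl-2-oxonon-7-en-1-yl dichloroacetate | ClC(Cl)C(=O)OCC(=O)[C@@H](CO[Si](C)(C)C(C)(C)C)[C@H](C)CCC=C(C)C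
F5 | step 7 | 3-chloro-4-hydroxy-4-[(2R,3R)-1-(tert-butyldimethylsilyloxy)-3,7-dimethyloct-6-en-2-yl]dihydrofuran-2(3H)-one (mixture at C3 and C4) | ClC1C(=O)OCC1(O)[C@@H](CO[Si](C)(C)C(C)(C)C)[C@H](C)CCC=C(C)C
F6 | step 15 | (1S,2S)-1-iodo-2-[3-(1-ethoxyethoxy)prop-1-en-2-yl]cyclopropane | CCOC(C)OCC(=C)[C@@H]1C[C@@H]1I
F0 | step 20 | none | none
F7 | step 22 | side-chain 4′,5′-epoxide of 34 (mixture at the epoxide CH) | CC(=O)O[C@@H]1C[C@@H](C)[C@@H]2C[C@@H]2C2=C(COC2=O)[C@@H]1[C@H](C)CCC1OC1(C)C
F8 | step 22 | 5′-hydroxy-4′-(phenylselanyl) derivative of 34 | CC(=O)O[C@@H]1C[C@@H](C)[C@@H]2C[C@@H]2C2=C(COC2=O)[C@@H]1[C@H](C)CCC([Se]c1ccccc1)C(C)(C)O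
F9 | step 22 | selenoxide of F8 | CC(=O)O[C@@H]1C[C@@H](C)[C@@H]2C[C@@H]2C2=C(COC2=O)[C@@H]1[C@H](C)CCC([Se](=O)c1ccccc1)C(C)(C)O
F10 | step 22 | (E)-allylic tertiary alcohol corresponding to 35 | CC(=O)O[C@@H]1C[C@@H](C)[C@@H]2C[C@@H]2C2=C(COC2=O)[C@@H]1[C@H](C)C/C=C/C(C)(C)O
A1 | alternative 1 | cis-bicyclo[5.2.0]nonane with ring-fusion tertiary alcohol and cyclobutyl mesylate | CC(C)(C)[Si](C)(C)O[C@@H]1C[C@@H](C)[C@@H]2C[C@H](OS(C)(=O)=O)[C@]2(O)[C@@H](COCc3ccc(OC)cc3)[C@@H]1[C@H](C)CCC=C(C)C
A2 | alternative 1 | cis-bicyclo[6.1.0]nonan-2-one (cyclopropyl ketone) | CC(C)(C)[Si](C)(C)O[C@@H]1C[C@@H](C)[C@@H]2C[C@@H]2C(=O)[C@@H](COCc2ccc(OC)cc2)[C@@H]1[C@H](C)CCC=C(C)C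
A3 | alternative 2 | eleven-membered keto-phosphonate lactone (mixture at the phosphonate carbon) | CC(C)(C)[Si](C)(C)O[C@@H]1C[C@@H](C)[C@@H]2C[C@@H]2C(P(=O)(OCC)OCC)C(=O)OCC(=O)[C@@H]1[C@H](C)CCC=C(C)C
A4 | alternative 2 | silyl-protected tricyclic butenolide | CC(C)(C)[Si](C)(C)O[C@@H]1C[C@@H](C)[C@@H]2C[C@@H]2C2=C(COC2=O)[C@@H]1[C@H](C)CCC=C(C)C
A5 | alternative 3 | butenolide-fused 2-methylene-6-[(E)-propenyl]-3,6-dihydro-2H-pyran | C=C1O[C@H](/C=C/C)C2=C(COC2=O)[C@@H]1[C@H](C)CCC=C(C)C
A6 | alternative 3 | butenolide-fused cyclooctadienone | O=C1C[C@@H](C)/C=C\C2=C(COC2=O)[C@@H]1[C@H](C)CCC=C(C)C
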